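## The problem

Target 15 (CNP0316331.1) is a trans‑3‑hydroxyflavanone: the resorcinol‑type ring A is fused through C4a–C8a to the dihydropyranone ring C, ring B sits on C2, three prenyl (3‑methylbut‑2‑enyl) groups occupy C8, C3' and C5', and free phenols stand at C7 and C4'. The only stereocentres are the neighbouring C2 and C3, both R, with the C2 aryl group and the C3 hydroxyl trans on ring C. Both are base‑labile, because C3 is α to the C4 carbonyl and an enolate there can expel O1 from the β‑carbon C2 by retro‑oxa‑Michael opening, which erases C2. A C2 aryl group already in place can steer a reagent to the opposite face of C3, whereas the reverse order would leave the fragile C2–O1 or C2–aryl bond to be made last; C2 is therefore set first and C3 under its control. The three electron‑rich trisubstituted alkenes rule out hydrogenolysis, peracids and other electrophilic oxidants, and they cyclise onto their ortho phenols in strong acid, so the phenol protection must come off under mild acid. The C8 prenyl lies between the two ring A oxygens, which makes its placement a regiochemical problem of its own. The feature that opens the key step is C2 itself: when ring B is carried as a benzyl ether on the ring A oxygen that becomes O1, the O–CH2 group is a C–H site activated by the oxygen and by an electron‑rich arene. It is the sixth atom counted from C3 if C3 is the terminal carbon of a diazomethyl ketone on C4a, so a carbenoid insertion forms C2–C3, closes ring C and creates C2 from an achiral precursor.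

## Retrosynthesis

**15 ⇒ 14.** The two phenolic O–CH2OCH3 bonds are cut. Acetal protection is preferred to benzyl ethers, whose hydrogenolysis would saturate the prenyl groups, and to aryl silyl ethers, which would not reliably survive the carbonate alkylation and amide‑base steps. Compound 14 is no simpler in skeleton, but it has no acidic phenols, which the base and carbenoid chemistry upstream require. The forward step must cleave two acetals without letting the liberated phenols add to their ortho prenyl groups.

**14 ⇒ 13.** The C3–O bond is cut. C3 is the carbenoid carbon of the ring‑forming step and cannot carry oxygen at that stage, so the hydroxyl has to follow ring closure. Doing it then also lets the C2 aryl group direct the reagent. Oxidative routes through an alkene are excluded by the prenyl groups. Flavanone 13 has one stereocentre and no α‑ketol. The forward reaction must hydroxylate the enolate anti to the aryl group faster than the enolate can expel O1.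

**13 ⇒ 12.** The C2–C3 bond is cut; this is the key disconnection. The neighbouring cut at O1–C2 (conjugate addition of the phenol to an enone) is reversible and hard to make enantioselective for an unactivated substrate. A cut at C2–C1' would need a hindered, diprenylated aryl metal. Diazoketone 12 is achiral, has no ring C, and consists of two aromatic halves joined by one ether bond. The forward reaction asks a chiral dirhodium carboxylate to distinguish two enantiotopic benzylic hydrogens and to prefer C–H insertion over attack on the ether oxygen.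

**12 ⇒ 10 (through 11).** The C3=N2 unit is removed to leave methyl ketone 10. This avoids an acid chloride and diazomethane next to acid‑labile acetals and lets the acetyl group of the ring A starting material serve as C3–C4. An unactivated methyl ketone does not accept a diazo group directly, so the forward step activates it transiently as trifluoroacetyl diketone 11, which is cleaved during the transfer.

**10 ⇒ 4 + 9.** The O1–CH2 ether bond is cut. This is the convergent point: ring A phenol 4 and ring B benzyl bromide 9 are of similar size and are made independently. The forward reaction is an alkylation of a hydrogen‑bonded phenol flanked by two substituents, which a reactive 4‑alkoxybenzyl bromide should manage.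

**4 ⇒ 3 ⇒ 1 + 2.** The C7 acetal and then the C8–prenyl bond are cut, leading to 2,4‑dihydroxyacetophenone 1 and prenyl bromide 2. Direct C‑alkylation is the shortest way to put the prenyl between the two oxygens. It asks for selectivity for C3 over C5 and oxygen, and then for the free hydroxyl over the chelated one.

**9 ⇒ 8 ⇒ 7 ⇒ 6 ⇒ 5 + 2.** The C–Br bond, the benzylic oxidation level, the C4' acetal and both aryl–prenyl bonds are taken back to 4‑hydroxybenzaldehyde 5 and two equivalents of prenyl bromide 2. The formyl group blocks the para position and later becomes C2. The forward sequence asks for twofold ortho C‑alkylation and for neutral conditions in the bromination.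

## Roads not taken

**Alternative 1:** Ring A is cut at C4a–C8a and C5–C6, so that the benzene ring is assembled by Diels–Alder cycloaddition around a prenyl group already in place.
- **Forward step:** the diene 1‑methoxy‑2‑(3‑methylbut‑2‑enyl)‑1,3‑bis(trimethylsilyloxy)buta‑1,3‑diene A2 would add to the terminal ynone syn‑5‑(tert‑butyldimethylsilyloxy)‑4‑(methoxymethoxy)‑5‑[4‑(methoxymethoxy)‑3,5‑diprenylphenyl]pent‑1‑yn‑3‑one A3. Loss of methanol would aromatise the adduct to the resorcinol ketone syn‑1‑(2,4‑dihydroxy‑3‑prenylphenyl)‑3‑(tert‑butyldimethylsilyloxy)‑2‑(methoxymethoxy)‑3‑[4‑(methoxymethoxy)‑3,5‑diprenylphenyl]propan‑1‑one A1. Desilylation and an invertive Mitsunobu closure at C2 would then form ring C.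
- **Merits:** the C8 prenyl is placed between the two oxygens by construction. This is better than step 1 of the chosen route, which alkylates an ambident phenoxide and relies on separation. Both stereocentres are set in an open chain.
- **Weak points:** A3 has a stereocentre α to the ynone carbonyl and a β‑silyloxy group, so epimerisation and β‑elimination threaten during a thermal cycloaddition with a hindered 2‑substituted diene. The closing displacement takes place at a benzylic carbon para to an alkoxy group, which ionises easily and puts the C2 configuration at risk. Two highly functionalised partners make the sequence longer.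
- **Comparison:** the chosen plan concedes the regiocontrol. Against that it buys both arenes, creates C2 late and catalytically, and never passes C2 through an ionisable leaving group.

**Alternative 2:** The O1–C8a bond is cut with ring A at the oxidation level of a cyclohexane‑1,3‑dione.
- **Forward step:** the hydroxy triketone 4‑[3‑hydroxy‑2‑(methoxymethoxy)‑3‑[4‑(methoxymethoxy)‑3,5‑diprenylphenyl]propanoyl]‑2‑prenylcyclohexane‑1,3‑dione A5 would cyclise under mild acid with molecular sieves. The C2 hydroxyl condenses with the dione carbonyl that becomes C8a and gives the 5,6‑dihydro compound A4 (C7 enol form). Dehydrogenation across C5–C6 would then aromatise ring A.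
- **Merits:** the prenyl is fixed at the central carbon of a 1,3‑dione, again with better regiocontrol than the chosen step 1. The closure does not touch the C2–O bond. The C3 oxygen is present from the start, so no flavanone enolate is needed; in this respect the road is better than step 10 of the chosen route.
- **Weak points:** the aromatisation has to be done in the presence of three prenyl groups. Quinone‑type and metal‑based dehydrogenation reagents attack such groups, and the newly formed C7 phenol next to the C8 prenyl is prone to oxidative chromene formation. A5 requires acylation at the γ‑carbon of a 2‑substituted dione with an α,β‑dioxygenated acyl donor that is open to epimerisation.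
- **Comparison:** the chosen plan keeps ring A aromatic throughout and needs no oxidation‑state change near the prenyl groups. The price is the late hydroxylation.

**Alternative 3:** The C3–C4 bond is cut.
- **Forward step:** in the racemic dialdehyde 2‑[1‑[4‑(methoxymethoxy)‑3,5‑diprenylphenyl]‑2‑oxoethoxy]‑4‑(methoxymethoxy)‑3‑prenylbenzaldehyde A7, a chiral triazolium‑derived carbene with an amine base would turn the ring A aldehyde into an acyl‑anion equivalent. This adds to the α‑aryloxy aldehyde, whose stereocentre racemises under the base. A dynamic kinetic resolution could thus give (2R,3R)‑3‑hydroxy‑7,4'‑bis(methoxymethoxy)‑8,3',5'‑triprenylflavanone A6, which is identical with 14.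
- **Merits:** one metal‑free step would form ring C, both stereocentres and the C3 hydroxyl. That is shorter than the three operations of the chosen route (diazo transfer, insertion, hydroxylation) and avoids a flavanone enolate. In step economy after fragment union this road is the better one.
- **Weak points:** the electron‑rich ring A aldehyde is the poorer electrophile towards the carbene, so the aliphatic aldehyde may become the acyl anion and give the isomeric ketol or intermolecular products. The secondary α‑ketol A6 remains exposed to base and carbene (retro‑benzoin, C3 epimerisation, ketol shift). A7 is an enolisable, oxidation‑prone aldehyde that needs its own multistep preparation.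
- **Comparison:** the chosen plan sets against the shorter endgame an irreversible C–C bond formation from a stable achiral precursor, one stereocentre at a time with separate means of control, and closer precedent for the bond type.

Key step: step 9

Assumption: one enantiomer of the catalyst is taken to favour insertion into the hydrogen that leads to (2S)‑13; that enantiomer is chosen by trial.

## Route

Step 1
Reactants: 1 2,4‑dihydroxyacetophenone; 2 prenyl bromide (1‑bromo‑3‑methylbut‑2‑ene)
Product: 3 1‑[2,4‑dihydroxy‑3‑(3‑methylbut‑2‑enyl)phenyl]ethanone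
Conditions: KOH (10% aq), 0 °C to rt
Reagents that add atoms: none
Why: C‑alkylation of an ambident phenoxide; water hydrogen‑bonds the oxygens and C3, ortho to both of them, is the most nucleophilic carbon, so the 3‑prenyl isomer should be the main C‑alkylated product, with the 5‑prenyl, O‑prenyl and bis‑prenyl by‑products removed by chromatography.

Step 2
Reactants: 3 1‑[2,4‑dihydroxy‑3‑(3‑methylbut‑2‑enyl)phenyl]ethanone
Product: 4 1‑[2‑hydroxy‑4‑(methoxymethoxy)‑3‑(3‑methylbut‑2‑enyl)phenyl]ethanone
Conditions: MOMCl, K2CO3, acetone, rt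
Reagents that add atoms: chloromethyl methyl ether, COCCl
Why: Williamson‑type O‑alkylation; the C2 hydroxyl is held in a hydrogen bond to the acetyl carbonyl and is flanked on both sides, so only the C4 hydroxyl should react.

Step 3
Reactants: 5 4‑hydroxybenzaldehyde; 2 prenyl bromide (first of the two equivalents consumed)
Product: 6 4‑hydroxy‑3,5‑bis(3‑methylbut‑2‑enyl)benzaldehyde
Conditions: KOH (10% aq), prenyl bromide (2.5 equiv in all), 0 °C to rt
Reagents that add atoms: prenyl bromide (second equivalent), CC(C)=CCBr
Why: Twofold ortho C‑alkylation of the phenoxide in water, one equivalent of prenyl bromide per ortho carbon; the formyl group blocks the para position, so only the two ortho carbons are available, and mono‑prenyl phenol recovered at chromatography can be put through the same conditions again.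

Step 4
Reactants: 6 4‑hydroxy‑3,5‑bis(3‑methylbut‑2‑enyl)benzaldehyde
Product: 7 4‑(methoxymethoxy)‑3,5‑bis(3‑methylbut‑2‑enyl)benzaldehyde
Conditions: MOMCl, K2CO3, acetone, reflux
Reagents that add atoms: chloromethyl methyl ether, COCCl
Why: Williamson‑type O‑alkylation of an acidic 4‑formylphenol; the ortho CH2 groups hinder the oxygen only moderately, and the small, reactive chloromethyl ether should still reach it.

Step 5
Reactants: 7 4‑(methoxymethoxy)‑3,5‑bis(3‑methylbut‑2‑enyl)benzaldehyde
Product: 8 [4‑(methoxymethoxy)‑3,5‑bis(3‑methylbut‑2‑enyl)phenyl]methanol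
Conditions: NaBH4, MeOH, 0 °C
Reagents that add atoms: none
Why: Hydride reduction of an aryl aldehyde; the acetal and the isolated alkenes are inert to borohydride.

Step 6
Reactants: 8 [4‑(methoxymethoxy)‑3,5‑bis(3‑methylbut‑2‑enyl)phenyl]methanol
Product: 9 5‑(bromomethyl)‑2‑(methoxymethoxy)‑1,3‑bis(3‑methylbut‑2‑enyl)benzene
Conditions: CBr4, PPh3, CH2Cl2, 0 °C
Reagents that add atoms: carbon tetrabromide, BrC(Br)(Br)Br
Why: Appel reaction; the neutral conditions spare the acetal and the alkenes, and the reactive 4‑alkoxybenzyl bromide is used at once without storage.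

Step 7
Reactants: 4 1‑[2‑hydroxy‑4‑(methoxymethoxy)‑3‑(3‑methylbut‑2‑enyl)phenyl]ethanone; 9 5‑(bromomethyl)‑2‑(methoxymethoxy)‑1,3‑bis(3‑methylbut‑2‑enyl)benzene
Product: 10 1‑[2‑[4‑(methoxymethoxy)‑3,5‑diprenylbenzyloxy]‑4‑(methoxymethoxy)‑3‑prenylphenyl]ethanone
Conditions: K2CO3, n‑Bu4NI (cat.), DMF, 50 °C
Reagents that add atoms: none
Why: Williamson ether synthesis; a polar aprotic solvent and mild heating break the intramolecular hydrogen bond of the flanked phenol, and the benzylic bromide is reactive enough to alkylate the hindered phenoxide at oxygen.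

Step 8
Reactants: 10 1‑[2‑[4‑(methoxymethoxy)‑3,5‑diprenylbenzyloxy]‑4‑(methoxymethoxy)‑3‑prenylphenyl]ethanone
Product: 12 2‑diazo‑1‑[2‑[4‑(methoxymethoxy)‑3,5‑diprenylbenzyloxy]‑4‑(methoxymethoxy)‑3‑prenylphenyl]ethanone, via trifluoroacetyl diketone 11 (not isolated)
Conditions: LiN(SiMe3)2, THF, −78 °C; CF3CO2CH2CF3, −78 °C; aq NH4Cl work‑up; then MsN3, Et3N, H2O, MeCN, rt
Reagents that add atoms: 2,2,2‑trifluoroethyl trifluoroacetate, O=C(OCC(F)(F)F)C(F)(F)F (trifluoroacetyl group of 11); methanesulfonyl azide, CS(=O)(=O)N=[N+]=[N-] (diazo nitrogens of 12)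
Why: Detrifluoroacetylative diazo transfer; Claisen‑type trifluoroacetylation of the kinetic enolate gives a 1,3‑diketone acidic enough for sulfonyl azide transfer under amine base, and the trifluoroacetyl group is expelled in the fragmentation, leaving the diazomethyl ketone.

Step 9
Reactants: 12 2‑diazo‑1‑[2‑[4‑(methoxymethoxy)‑3,5‑diprenylbenzyloxy]‑4‑(methoxymethoxy)‑3‑prenylphenyl]ethanone
Product: 13 (2S)‑7‑(methoxymethoxy)‑2‑[4‑(methoxymethoxy)‑3,5‑diprenylphenyl]‑8‑prenylchroman‑4‑one
Conditions: Rh2(PTTL)4 (dirhodium tetrakis[N‑phthaloyl‑tert‑leucinate], 2 mol %, the enantiomer that gives the (2S) ketone), CH2Cl2, 0 °C to rt, slow addition of 12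
Reagents that add atoms: none
Why: The catalyst attacks the diazo carbon of 12, nitrogen is lost and an electrophilic divalent‑rhodium carbenoid forms at C3. The carbenoid carbon then inserts into one benzylic O–CH2 hydrogen through a concerted, asynchronous three‑centre transition state with hydride‑transfer character, forming C2–C3 and releasing the catalyst. The closest known reaction type is the dirhodium tetracarboxylate‑catalysed intramolecular C–H insertion of 2‑alkoxyaryl diazomethyl ketones to chroman‑4‑ones, including chiral carboxylate variants. Ring C closes by C2–C3 bond formation as a 1,6‑insertion through a six‑membered array (C3, C4, C4a, C8a, O1, C2); no five‑membered ring can form because the atom in that position is O1 and carries no hydrogen. The new stereocentre C2 is set by the catalyst alone, whose phthalimido‑tert‑leucinate ligand wall distinguishes the two enantiotopic benzylic hydrogens of the achiral substrate. The step needs site selectivity, chemoselectivity for insertion over oxonium‑ylide formation at O1 with 1,2‑benzyl shift, and enantioselectivity. Site selectivity follows from geometry: the C8 prenyl CH2 and the C7 acetal are meta and para to the acyl group and cannot reach C3, and the ring B alkenes could only be reached through a macrocyclic or intermolecular path that slow addition suppresses. Insertion is favoured because the C–H bond is activated by O1 and by the electron‑rich 4‑alkoxyaryl ring, while the O1 lone pair is partly delocalised into the acyl‑bearing ring A and is screened by the bulky ligands.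

Step 10
Reactants: 13 (2S)‑7‑(methoxymethoxy)‑2‑[4‑(methoxymethoxy)‑3,5‑diprenylphenyl]‑8‑prenylchroman‑4‑one
Product: 14 (2R,3R)‑3‑hydroxy‑7‑(methoxymethoxy)‑2‑[4‑(methoxymethoxy)‑3,5‑diprenylphenyl]‑8‑prenylchroman‑4‑one
Conditions: LiN(SiMe3)2, THF, −78 °C; 2‑(phenylsulfonyl)‑3‑phenyloxaziridine, −78 °C; aq NH4Cl at −78 °C
Reagents that add atoms: 2‑(phenylsulfonyl)‑3‑phenyloxaziridine, O=S(=O)(c1ccccc1)N1OC1c1ccccc1
Why: Enolate hydroxylation with an N‑sulfonyloxaziridine; the oxidant approaches the enolate face anti to the C2 aryl group, giving the trans ketol, and the low temperature and the covalent lithium enolate are meant to outrun β‑elimination of O1. The C2 descriptor changes from S to R only because the oxygenated C3 now outranks the aryl carbon.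

Step 11
Reactants: 14 (2R,3R)‑3‑hydroxy‑7‑(methoxymethoxy)‑2‑[4‑(methoxymethoxy)‑3,5‑diprenylphenyl]‑8‑prenylchroman‑4‑one
Product: 15 (2R,3R)‑3,7‑dihydroxy‑2‑[4‑hydroxy‑3,5‑bis(3‑methylbut‑2‑enyl)phenyl]‑8‑(3‑methylbut‑2‑enyl)chroman‑4‑one
Conditions: HCl (3 M aq), MeOH, rt to 40 °C
Reagents that add atoms: none
Why: Acid‑catalysed transacetalisation of the two aryl methoxymethyl ethers with methanol; acetal cleavage is faster than protonation of the trisubstituted alkenes under dilute acid, and neither stereocentre is enolised under these conditions.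

## Compound list

1 | 2,4‑dihydroxyacetophenone | CC(=O)c1ccc(O)cc1O | starting material
2 | prenyl bromide (1‑bromo‑3‑methylbut‑2‑ene) | CC(C)=CCBr | starting material
3 | 1‑[2,4‑dihydroxy‑3‑(3‑methylbut‑2‑enyl)phenyl]ethanone | CC(=O)c1ccc(O)c(CC=C(C)C)c1O | intermediate
4 | 1‑[2‑hydroxy‑4‑(methoxymethoxy)‑3‑(3‑methylbut‑2‑enyl)phenyl]ethanone | CC(=O)c1ccc(OCOC)c(CC=C(C)C)c1O | intermediate
5 | 4‑hydroxybenzaldehyde | O=Cc1ccc(O)cc1 | starting material
6 | 4‑hydroxy‑3,5‑bis(3‑methylbut‑2‑enyl)benzaldehyde | O=Cc1cc(CC=C(C)C)c(O)c(CC=C(C)C)c1 | intermediate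
7 | 4‑(methoxymethoxy)‑3,5‑bis(3‑methylbut‑2‑enyl)benzaldehyde | O=Cc1cc(CC=C(C)C)c(OCOC)c(CC=C(C)C)c1 | intermediate
8 | [4‑(methoxymethoxy)‑3,5‑bis(3‑methylbut‑2‑enyl)phenyl]methanol | OCc1cc(CC=C(C)C)c(OCOC)c(CC=C(C)C)c1 | intermediate
9 | 5‑(bromomethyl)‑2‑(methoxymethoxy)‑1,3‑bis(3‑methylbut‑2‑enyl)benzene | BrCc1cc(CC=C(C)C)c(OCOC)c(CC=C(C)C)c1 | intermediate
10 | 1‑[2‑[4‑(methoxymethoxy)‑3,5‑diprenylbenzyloxy]‑4‑(methoxymethoxy)‑3‑prenylphenyl]ethanone | CC(=O)c1ccc(OCOC)c(CC=C(C)C)c1OCc1cc(CC=C(C)C)c(OCOC)c(CC=C(C)C)c1 | intermediate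
11 | 4,4,4‑trifluoro‑1‑[2‑[4‑(methoxymethoxy)‑3,5‑diprenylbenzyloxy]‑4‑(methoxymethoxy)‑3‑prenylphenyl]butane‑1,3‑dione (trifluoroacetyl diketone, used crude in step 8) | O=C(CC(=O)C(F)(F)F)c1ccc(OCOC)c(CC=C(C)C)c1OCc1cc(CC=C(C)C)c(OCOC)c(CC=C(C)C)c1 | intermediate
12 | 2‑diazo‑1‑[2‑[4‑(methoxymethoxy)‑3,5‑diprenylbenzyloxy]‑4‑(methoxymethoxy)‑3‑prenylphenyl]ethanone | [N-]=[N+]=CC(=O)c1ccc(OCOC)c(CC=C(C)C)c1OCc1cc(CC=C(C)C)c(OCOC)c(CC=C(C)C)c1 | intermediate
13 | (2S)‑7‑(methoxymethoxy)‑2‑[4‑(methoxymethoxy)‑3,5‑diprenylphenyl]‑8‑prenylchroman‑4‑one | CC(C)=CCc1cc([C@H]2Oc3c(ccc(OCOC)c3CC=C(C)C)C(=O)C2)cc(CC=C(C)C)c1OCOC | intermediate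
14 | (2R,3R)‑3‑hydroxy‑7‑(methoxymethoxy)‑2‑[4‑(methoxymethoxy)‑3,5‑diprenylphenyl]‑8‑prenylchroman‑4‑one | CC(C)=CCc1cc([C@H]2Oc3c(ccc(OCOC)c3CC=C(C)C)C(=O)[C@@H]2O)cc(CC=C(C)C)c1OCOC | intermediate
15 | (2R,3R)‑3,7‑dihydroxy‑2‑[4‑hydroxy‑3,5‑bis(3‑methylbut‑2‑enyl)phenyl]‑8‑(3‑methylbut‑2‑enyl)chroman‑4‑one | CC(C)=CCc1cc([C@H]2Oc3c(ccc(O)c3CC=C(C)C)C(=O)[C@@H]2O)cc(CC=C(C)C)c1O | target

## Step count and risk

Total step count: 11. Longest linear sequence: 9 steps (steps 3, 4, 5, 6, 7, 8, 9, 10, 11).

**Step 9 (key step).**
- **What may go wrong:** the O1 lone pair may attack the carbenoid to give a five‑membered oxonium ylide, followed by 1,2‑shift of the electron‑rich benzyl group. The carbenoid may also add to ring B in a Buchner‑type reaction or dimerise. An acceptor‑only carbenoid reacts through an early transition state, so discrimination of the enantiotopic hydrogens may be weak. The C8 prenyl twists the benzyloxy group out of the ring A plane, which may make O1 more nucleophilic than a simple aryl ether oxygen.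
- **Within the disconnection:** the first adjustments are the ligand, for example the tetrachlorophthaloyl analogue Rh2(TCPTTL)4 of the appropriate hand, and the addition rate.
- **Fallback (ring C closed at O1–C2 instead):** it sets out from 4 and 7. Claisen–Schmidt condensation (KOH, EtOH, rt) gives the chalcone (E)‑1‑[2‑hydroxy‑4‑(methoxymethoxy)‑3‑prenylphenyl]‑3‑[4‑(methoxymethoxy)‑3,5‑diprenylphenyl]prop‑2‑en‑1‑one F1. NaOAc in refluxing EtOH cyclises it by oxa‑Michael addition to the racemic flavanone 7‑(methoxymethoxy)‑2‑[4‑(methoxymethoxy)‑3,5‑diprenylphenyl]‑8‑prenylchroman‑4‑one F2. Kinetic resolution by asymmetric transfer hydrogenation with RuCl(p‑cymene)[(R,R)‑TsDPEN] and HCO2H/Et3N is expected to reduce the (2R) antipode to the cis alcohol (2R,4R)‑7‑(methoxymethoxy)‑2‑[4‑(methoxymethoxy)‑3,5‑diprenylphenyl]‑8‑prenylchroman‑4‑ol F3 and to leave the (2S) ketone. The route is rejoined at 13, at the cost of half the material.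

**Step 10.**
- **What may go wrong:** the enolate may expel the O1 phenoxide by β‑elimination, opening the ring and erasing C2. Facial selectivity may be incomplete, and the enolate may add to the sulfonylimine formed from the oxidant.
- **Fallback:** it sets out from 13. Soft enolisation with TMSOTf and Et3N in CH2Cl2 at −20 °C avoids a free enolate and gives the silyl enol ether (2S)‑7‑(methoxymethoxy)‑2‑[4‑(methoxymethoxy)‑3,5‑diprenylphenyl]‑8‑prenyl‑4‑(trimethylsilyloxy)‑2H‑chromene F4. Neutral oxidation with the same oxaziridine in CHCl3 at 50 °C, again anti to the aryl group and with silyl migration, gives the silyl ether (2R,3R)‑7‑(methoxymethoxy)‑2‑[4‑(methoxymethoxy)‑3,5‑diprenylphenyl]‑8‑prenyl‑3‑(trimethylsilyloxy)chroman‑4‑one F5. Brief treatment with aqueous citric acid in THF cleaves the silyl ether and the route is rejoined at 14.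

**Step 11.**
- **What may go wrong:** the liberated C7 and C4' phenols may add to their ortho prenyl alkenes under acid (chroman formation), or methanol and HCl may add across the alkenes, in competition with acetal cleavage.
- **Fallback:** it sets out from 14. TMSOTf and 2,2'‑bipyridyl in CH2Cl2 at 0 °C exchange both aryl acetals for silyl ethers without a Brønsted acid and silylate the C3 hydroxyl, giving (2R,3R)‑2‑[3,5‑diprenyl‑4‑(trimethylsilyloxy)phenyl]‑8‑prenyl‑3,7‑bis(trimethylsilyloxy)chroman‑4‑one F6. Addition of water at neutral pH hydrolyses the three silyl ethers and the route is rejoined at 15.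

**Step 1.**
- **What may go wrong:** alkylation may occur at C5, at oxygen or twice, because the phenoxide is ambident and C3 is the more hindered of the two activated carbons.
- **Fallback:** it sets out from 1. O‑alkylation of the free C4 hydroxyl with 3‑chloro‑3‑methylbut‑1‑yne (K2CO3, KI, CuI, acetone, reflux) gives 1‑[2‑hydroxy‑4‑(2‑methylbut‑3‑yn‑2‑yloxy)phenyl]ethanone F7. Semihydrogenation (H2, Pd/CaCO3 poisoned with Pb(OAc)2, quinoline, EtOAc) gives 1‑[2‑hydroxy‑4‑(2‑methylbut‑3‑en‑2‑yloxy)phenyl]ethanone F8. Aromatic Claisen rearrangement in hot N,N‑diethylaniline moves the allyl unit to C3, the ortho carbon favoured by bond fixation in the chelated ketone, with allylic transposition to the prenyl group. The route is rejoined at 3.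

**Step 3.**
- **What may go wrong:** the second alkylation may stall at the mono‑prenyl stage and O‑alkylation may compete, because the formyl group lowers the carbon nucleophilicity of the phenoxide.
- **Fallback:** it sets out from 5. Bromination (Br2, AcOH, rt) gives 3,5‑dibromo‑4‑hydroxybenzaldehyde F9. Protection (MOMCl, K2CO3, acetone) gives 3,5‑dibromo‑4‑(methoxymethoxy)benzaldehyde F10. Twofold Stille coupling with tributyl(3‑methylbut‑2‑enyl)stannane and Pd(PPh3)4 in DMF at 90 °C attaches both prenyl groups through their CH2 carbon. The route is rejoined at 7.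

## Further compounds

F1 | step 9 | (E)‑1‑[2‑hydroxy‑4‑(methoxymethoxy)‑3‑prenylphenyl]‑3‑[4‑(methoxymethoxy)‑3,5‑diprenylphenyl]prop‑2‑en‑1‑one | COCOc1ccc(C(=O)/C=C/c2cc(CC=C(C)C)c(OCOC)c(CC=C(C)C)c2)c(O)c1CC=C(C)C
F2 | step 9 | racemic 7‑(methoxymethoxy)‑2‑[4‑(methoxymethoxy)‑3,5‑diprenylphenyl]‑8‑prenylchroman‑4‑one | CC(C)=CCc1cc(C2Oc3c(ccc(OCOC)c3CC=C(C)C)C(=O)C2)cc(CC=C(C)C)c1OCOC
F3 | step 9 | (2R,4R)‑7‑(methoxymethoxy)‑2‑[4‑(methoxymethoxy)‑3,5‑diprenylphenyl]‑8‑prenylchroman‑4‑ol | O[C@@H]1C[C@H](c2cc(CC=C(C)C)c(OCOC)c(CC=C(C)C)c2)Oc2c(CC=C(C)C)c(OCOC)ccc21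
F4 | step 10 | (2S)‑7‑(methoxymethoxy)‑2‑[4‑(methoxymethoxy)‑3,5‑diprenylphenyl]‑8‑prenyl‑4‑(trimethylsilyloxy)‑2H‑chromene | CC(C)=CCc1cc([C@H]2Oc3c(ccc(OCOC)c3CC=C(C)C)C(O[Si](C)(C)C)=C2)cc(CC=C(C)C)c1OCOC
F5 | step 10 | (2R,3R)‑7‑(methoxymethoxy)‑2‑[4‑(methoxymethoxy)‑3,5‑diprenylphenyl]‑8‑prenyl‑3‑(trimethylsilyloxy)chroman‑4‑one | CC(C)=CCc1cc([C@H]2Oc3c(ccc(OCOC)c3CC=C(C)C)C(=O)[C@@H]2O[Si](C)(C)C)cc(CC=C(C)C)c1OCOC
F6 | step 11 | (2R,3R)‑2‑[3,5‑diprenyl‑4‑(trimethylsilyloxy)phenyl]‑8‑prenyl‑3,7‑bis(trimethylsilyloxy)chroman‑4‑one | CC(C)=CCc1cc([C@H]2Oc3c(ccc(O[Si](C)(C)C)c3CC=C(C)C)C(=O)[C@@H]2O[Si](C)(C)C)cc(CC=C(C)C)c1O[Si](C)(C)C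
F7 | step 1 | 1‑[2‑hydroxy‑4‑(2‑methylbut‑3‑yn‑2‑yloxy)phenyl]ethanone | CC(=O)c1ccc(OC(C)(C)C#C)cc1O
F8 | step 1 | 1‑[2‑hydroxy‑4‑(2‑methylbut‑3‑en‑2‑yloxy)phenyl]ethanone | CC(=O)c1ccc(OC(C)(C)C=C)cc1O
F9 | step 3 | 3,5‑dibromo‑4‑hydroxybenzaldehyde | O=Cc1cc(Br)c(O)c(Br)c1
F10 | step 3 | 3,5‑dibromo‑4‑(methoxymethoxy)benzaldehyde | O=Cc1cc(Br)c(OCOC)c(Br)c1
A1 | alternative 1 | syn‑1‑(2,4‑dihydroxy‑3‑prenylphenyl)‑3‑(tert‑butyldimethylsilyloxy)‑2‑(methoxymethoxy)‑3‑[4‑(methoxymethoxy)‑3,5‑diprenylphenyl]propan‑1‑one | CC(C)=CCc1c(O)ccc(C(=O)[C@H](OCOC)[C@@H](O[Si](C)(C)C(C)(C)C)c2cc(CC=C(C)C)c(OCOC)c(CC=C(C)C)c2)c1O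
A2 | alternative 1 | 1‑methoxy‑2‑(3‑methylbut‑2‑enyl)‑1,3‑bis(trimethylsilyloxy)buta‑1,3‑diene | COC(O[Si](C)(C)C)=C(CC=C(C)C)C(=C)O[Si](C)(C)C
A3 | alternative 1 | syn‑5‑(tert‑butyldimethylsilyloxy)‑4‑(methoxymethoxy)‑5‑[4‑(methoxymethoxy)‑3,5‑diprenylphenyl]pent‑1‑yn‑3‑one | C#CC(=O)[C@H](OCOC)[C@@H](O[Si](C)(C)C(C)(C)C)c1cc(CC=C(C)C)c(OCOC)c(CC=C(C)C)c1
A4 | alternative 2 | 5,6‑dihydro precursor of the bis(methoxymethyl) dihydroflavonol, C7 enol form | CC(C)=CCC1=C(O)CCC2=C1O[C@H](c1cc(CC=C(C)C)c(OCOC)c(CC=C(C)C)c1)[C@@H](OCOC)C2=O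
A5 | alternative 2 | 4‑[3‑hydroxy‑2‑(methoxymethoxy)‑3‑[4‑(methoxymethoxy)‑3,5‑diprenylphenyl]propanoyl]‑2‑prenylcyclohexane‑1,3‑dione | CC(C)=CCC1C(=O)CCC(C(=O)[C@H](OCOC)[C@H](O)c2cc(CC=C(C)C)c(OCOC)c(CC=C(C)C)c2)C1=O
A6 | alternative 3 | (2R,3R)‑3‑hydroxy‑7,4'‑bis(methoxymethoxy)‑8,3',5'‑triprenylflavanone (identical with 14) | CC(C)=CCc1cc([C@H]2Oc3c(ccc(OCOC)c3CC=C(C)C)C(=O)[C@@H]2O)cc(CC=C(C)C)c1OCOC
A7 | alternative 3 | racemic 2‑[1‑[4‑(methoxymethoxy)‑3,5‑diprenylphenyl]‑2‑oxoethoxy]‑4‑(methoxymethoxy)‑3‑prenylbenzaldehyde | O=Cc1ccc(OCOC)c(CC=C(C)C)c1OC(C=O)c1cc(CC=C(C)C)c(OCOC)c(CC=C(C)C)c1
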